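## The problem

CID53356209 is built from three oxygenated aryl units. Ring A (guaiacyl) carries a glycerol chain Cα–Cβ–Cγ. The Cβ oxygen is the 4-oxygen of ring B (syringyl). Ring B sits on C2 of a 2,3-dihydrobenzofuran whose benzo ring (ring C) bears 7-OMe and 5-CHO and whose C3 carries a hydroxymethyl carbon (C9).

There are four stereocentres in two pairs: Cα (S) and Cβ (R), erythro, and C2 (R) and C3 (S), trans. Within a pair one centre can steer the other: C3 is epimerisable while C9 is an ester, so trans is the thermodynamic outcome, and Cα and Cβ can be set together in one aldol event. The pairs are separated by the flat ring B and cannot influence each other. Each pair therefore needs its own source of absolute configuration, and the two halves must both be enantiopure when they are joined.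

The Cβ–O bond links a secondary carbon to a phenol oxygen flanked by two methoxy groups, so it is a hindered bond to make. Several groups are fragile: the aldehyde (reductants), the para-hydroxybenzylic alcohol at Cα (acid ionises it), the benzylic aryl ether C2–O1 (hydrogenolysis, acid, oxidation) and the free phenols.

The feature that opens the route is the O1–C2–C3 array. C2 bears an aryl group and C3 bears one carbon at the carboxyl level. These are the two carbons of a diarylacetylene that has taken up the ring C phenol oxygen at one end and carbon monoxide at the other.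

## Retrosynthesis

**Unmasking.** Target 29 is traced back to its dioxolane 28 and then to the bis-silyl ether 27. Only O–Si bonds and the acetal C–O bonds are cut. This keeps the aldehyde, the Cα carbinol and the ring A phenol covered until the end, and the last two operations need only buffered fluoride and dilute acid. Hydrogenolysis is excluded from the endgame on purpose, because the free aldehyde and the benzylic C–O bonds would be at risk.

**Cβ–O(ring B) ether.** Diol 27 comes from ester 26 by hydride, which also removes the acetate on C9. In 26 the Cβ–O bond is cut to give phenol 14 and α-hydroxy ester 25, joined by Mitsunobu etherification with inversion at Cβ.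
- The cut divides the molecule into two halves of similar size, each made enantiopure on its own, so the coupling gives a single diastereomer.
- Cutting Cα–Cβ instead (aldol on an aryloxyacetyl derivative of 14) would put five or six steps on the most valuable intermediate, and the standard syn aldol gives threo.
- Attaching the chain before the ring stereocentres are fixed would send an enantiopure chain through a racemic reduction and give diastereomers that differ only at remote centres.
- The forward reaction must achieve SN2 at a secondary carbon with a di-ortho-substituted phenol. The α-ester activates that carbon, and the inversion turns the easily made threo arrangement into the required erythro one.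

**Cα–Cβ bond.** Hydroxy ester 25 is traced through 24 and 23 to aldol adduct 22, made from glycolyl imide 20 (via its boron enolate 21) and aldehyde 16. A dihydroxylated cinnamate would have the same threo relationship, but its two secondary hydroxyls would still have to be told apart, and a Mitsunobu reaction on such a diol goes to the benzylic position. The glycolate aldol delivers the Cα oxygen free and the Cβ oxygen benzylated, so they are differentiated from the start. 16 comes from vanillin 15, and 20 from oxazolidinone 17 and acid chloride 18 through the lithium salt 19.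

**Ring stereocentres.** Phenol 14 is traced through acetate 13 to alcohol 12, the (2R,3S) half of racemic trans alcohol 11. 11 comes from racemic trans ester 10, the product of dissolving-metal reduction of the benzofuran C2=C3 bond in 9.
- A catalyst-controlled cis-hydrogenation of this tetrasubstituted, donor–acceptor double bond, followed by base epimerisation at C3, has no close precedent, so it is not used.
- The Mg/MeOH reduction gives trans directly under thermodynamic control.
- Absolute configuration then comes from an enzymatic kinetic resolution of the primary alcohol. The cost is half of 11, at a point reached from cheap materials.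

**Furan ring and C9 (key cut).** Acetal 9 comes from aldehyde 8. In 8 the O1–C2 and C3–C9 bonds are cut together, leading to alkynylphenol 7 with CO and methanol as reagents. The alternative of closing the benzofuran first and acylating C3 afterwards takes more steps and would pit C3 against the electron-rich rings B and C. The one-pot cyclisation–carbonylation places the carbon exactly where palladium sits after ring closure. The precursor has no ring C–O bond, no C9 and no stereocentre.

**Alkyne.** Phenol 7 is the deacetylation product of 6, which is cut at the aryl–alkyne bond into alkyne 3 and iodide 5 (Sonogashira coupling). The acetate in 5, made from 5-iodovanillin 4, prevents the coupling from running on to a carbonyl-free benzofuran. Alkyne 3 comes from aldehyde 2 by one-carbon homologation, and 2 from syringaldehyde 1.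

## Roads not taken

**Alternative 1:** The glycerol unit could be assembled on the finished phenylcoumaran by cutting Cβ–O and Cα–Cβ at once. Rh2(OAc)4 would convert ethyl diazoacetate A2 into a carbenoid, and the ring B phenol A4 would add to it. The resulting oxonium ylide would be trapped by 4-(benzyloxy)-3-methoxybenzaldehyde A3 under a chiral binaphthol–Zr(OtBu)4 co-catalyst to give the erythro α-aryloxy-β-hydroxy ester A1.
- Merits: the hindered aryl ether is formed at a carbenoid carbon and not by substitution, erythro arises directly, and the whole side chain is made in one step. For this part of the molecule it is clearly shorter than the fragment synthesis plus Mitsunobu used here (one step against seven).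
- Weak points: the 1,2-proton shift (plain O–H insertion) competes with aldol trapping, the more so with an acidic phenol and a poorly electrophilic, electron-rich aldehyde. Enantio- and diastereocontrol must be won on the most valuable intermediate, and the possible by-products differ from A1 only at centres remote from the ring stereocentres.
- It leaves the dihydrobenzofuran unsolved, since A4 must come from elsewhere.
- The chosen plan sets predictability against the shorter step count: Cα and Cβ are fixed by an auxiliary aldol and a stereospecific inversion on a small fragment that can be purified before it meets 14.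

**Alternative 2:** The ring could be made by contracting a flavanone, the cut being C3–C3a. PhI(OAc)2 and H2SO4 in trimethyl orthoformate would functionalise C3 of the (2R)-flavanone A6. The ring C carbon would migrate from the carbonyl carbon to C3, and the former carbonyl carbon would leave the ring as the methyl ester of trans dihydrobenzofuran A5.
- Merits: a single stereocentre is relayed into both ring centres with trans selectivity and without a resolution. In enantio-economy this is better than the chosen plan, which discards half of 11.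
- Weak points: ring contraction competes with dehydrogenation to the flavone and with migration of the C2 aryl group, which an electron-rich ring B favours (hence the mesylate in A5). The strongly acidic, oxidising medium excludes the aldehyde, so ring C carries bromine that must later be exchanged for a formyl group beside an ester. A6 can lose its configuration by reversible opening to the chalcone.
- The chosen plan sets against this a neutral key step that carries the aldehyde through and has no regiochemical alternative, at the price of the resolution.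

**Alternative 3:** The most direct cut follows biosynthesis: C3–C3a and O1–C2 in one oxidative step. Ag2O would oxidise the sinapoyl imide A8 and vanillin 15 to phenoxyl radicals. The β-carbon of A8 would couple with C5 of 15, and the vanillin oxygen would add to the quinone methide to give A7, with the auxiliary choosing the face.
- Merits: two simple components, no protection of the phenol or the aldehyde, and both ring bonds and both stereocentres formed in one step. It is by far the shortest route to the phenylcoumaran on paper, and the chosen plan cannot match it in step count.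
- Weak points: two different radicals must pair selectively. A sinapate radical prefers β–β homocoupling, and vanillin, with its formyl group, is harder to oxidise and less inclined to couple at C5, so the homodimer of A8 should dominate. Face selection by an auxiliary in a radical–radical coupling is usually modest.
- The chosen plan answers the pairing problem by construction: an aryl iodide and a terminal alkyne can combine in only one way, and the ring bonds are then made by an ionic organometallic sequence.

Key step: step 6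

## Route

Assumption: the lipase in step 10 acetylates the (2S,3R) enantiomer of 11 faster (to be confirmed by correlation of 12); if the preference is the reverse, the acetate formed is 13 itself and step 11 is not needed.
Remark: the racemates 10, 11 and F3 are written in SMILES as both enantiomers joined by a dot.

Step 1
Reactants: 1 syringaldehyde (4-hydroxy-3,5-dimethoxybenzaldehyde)
Product: 2 4-(benzyloxy)-3,5-dimethoxybenzaldehyde
Conditions: BnBr, K2CO3, DMF, 60 °C
Reagents that add atoms: benzyl bromide, BrCc1ccccc1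
Why: Williamson etherification of an acidic, formyl-activated phenol; DMF and gentle heating overcome the two flanking methoxy groups.

Step 2
Reactants: 2 4-(benzyloxy)-3,5-dimethoxybenzaldehyde
Product: 3 2-(benzyloxy)-5-ethynyl-1,3-dimethoxybenzene
Conditions: dimethyl (1-diazo-2-oxopropyl)phosphonate, K2CO3, MeOH, rt
Reagents that add atoms: dimethyl (1-diazo-2-oxopropyl)phosphonate, COP(=O)(OC)C(=[N+]=[N-])C(C)=O
Why: Seyferth–Gilbert homologation in the Ohira–Bestmann form; the non-enolisable aryl aldehyde is converted through the alkylidene carbene into the terminal alkyne.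

Step 3
Reactants: 4 5-iodovanillin (4-hydroxy-3-iodo-5-methoxybenzaldehyde)
Product: 5 4-formyl-2-iodo-6-methoxyphenyl acetate
Conditions: Ac2O, pyridine, rt
Reagents that add atoms: acetic anhydride, CC(=O)OC(C)=O
Why: O-acetylation masks the phenol so that the cross-coupling cannot run on to a benzofuran.

Step 4
Reactants: 3 2-(benzyloxy)-5-ethynyl-1,3-dimethoxybenzene, 5 4-formyl-2-iodo-6-methoxyphenyl acetate
Product: 6 2-{[4-(benzyloxy)-3,5-dimethoxyphenyl]ethynyl}-4-formyl-6-methoxyphenyl acetate
Conditions: Pd(PPh3)2Cl2 (3 mol%), CuI (5 mol%), Et3N, THF, rt, degassed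
Reagents that add atoms: none
Why: Sonogashira coupling of an aryl iodide with a terminal arylalkyne; it runs at room temperature, and the tertiary amine leaves the aryl acetate intact, so no heteroannulation can follow.

Step 5
Reactants: 6 2-{[4-(benzyloxy)-3,5-dimethoxyphenyl]ethynyl}-4-formyl-6-methoxyphenyl acetate
Product: 7 3-{[4-(benzyloxy)-3,5-dimethoxyphenyl]ethynyl}-4-hydroxy-5-methoxybenzaldehyde
Conditions: K2CO3 (0.2 equiv), MeOH–THF, 0 °C; AcOH quench
Reagents that add atoms: none
Why: Transesterification of an activated aryl acetate (formyl-stabilised phenoxide as leaving group) is fast at 0 °C, well below the temperature at which the phenoxide adds to an unactivated alkyne; copper and palladium residues are removed from 6 beforehand.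

Step 6
Reactants: 7 3-{[4-(benzyloxy)-3,5-dimethoxyphenyl]ethynyl}-4-hydroxy-5-methoxybenzaldehyde
Product: 8 methyl 2-[4-(benzyloxy)-3,5-dimethoxyphenyl]-5-formyl-7-methoxy-1-benzofuran-3-carboxylate
Conditions: PdCl2 (10 mol%), CuCl2 (3 equiv), NaOAc (3 equiv), CO (1 atm), MeOH, rt; dilute HCl work-up
Reagents that add atoms: carbon monoxide, [C-]#[O+]; methanol, CO
Why: Divalent palladium (PdCl2) binds the alkyne of 7, and the ring C phenol oxygen attacks the alkyne carbon bearing ring B from the face opposite the metal; this 5-endo-dig anti-oxypalladation closes the furan ring (O1–C2) and leaves a 3-benzofuranylpalladium chloride. CO inserts into the C3–Pd bond and methanol cleaves the acylpalladium, which forms the C3–C9 bond and the ester and releases zerovalent palladium; two equivalents of CuCl2 return it to the divalent state. The closest known reaction type is the PdCl2/CuCl2 cyclisation–alkoxycarbonylation of 2-alkynylphenols to benzofuran-3-carboxylates, of which this is a direct case with a diaryl alkyne. No stereocentre is formed. Regiochemistry is fixed by ring size, since only attack at the distal alkyne carbon gives a five-membered ring. The step needs CO insertion to be faster than protonolysis of the C3–Pd bond and than metal-free cycloisomerisation, both of which give the 3-unsubstituted benzofuran; a CO-saturated solution, NaOAc to take up the HCl and an excess of CuCl2 serve this, and the electron-rich ring B helps the alkyne bind the electrophilic metal. The formyl group is a spectator, and any dimethyl acetal formed is returned by the acidic work-up.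

Step 7
Reactants: 8 methyl 2-[4-(benzyloxy)-3,5-dimethoxyphenyl]-5-formyl-7-methoxy-1-benzofuran-3-carboxylate
Product: 9 methyl 2-[4-(benzyloxy)-3,5-dimethoxyphenyl]-5-(1,3-dioxolan-2-yl)-7-methoxy-1-benzofuran-3-carboxylate
Conditions: ethylene glycol, p-TsOH (cat.), toluene, reflux, Dean–Stark
Reagents that add atoms: ethane-1,2-diol, OCCO
Why: Acid-catalysed acetalisation with azeotropic removal of water; the aldehyde must be masked before the electron-transfer and hydride reductions, and the conjugated heteroaryl ester does not exchange.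

Step 8
Reactants: 9 methyl 2-[4-(benzyloxy)-3,5-dimethoxyphenyl]-5-(1,3-dioxolan-2-yl)-7-methoxy-1-benzofuran-3-carboxylate
Product: 10 methyl rac-(2R,3R)-2-[4-(benzyloxy)-3,5-dimethoxyphenyl]-5-(1,3-dioxolan-2-yl)-7-methoxy-2,3-dihydro-1-benzofuran-3-carboxylate (trans)
Conditions: Mg turnings (excess), MeOH–THF, 0 °C → rt; aq NH4Cl
Reagents that add atoms: none
Why: Dissolving-metal (Mg/MeOH) conjugate reduction of the donor–acceptor C2=C3 bond of a benzofuran-3-carboxylate, by electron transfer, protonation at C2, second electron transfer and protonation of the ester enolate. C3 equilibrates under Mg(OMe)2 to the trans arrangement, so the relative configuration of C2 and C3 is set under thermodynamic control and the product is racemic; ring opening by β-elimination is the reverse of a 5-endo-trig closure and is slow, and benzyl ether and acetal are inert.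

Step 9
Reactants: 10 methyl rac-(2R,3R)-2-[4-(benzyloxy)-3,5-dimethoxyphenyl]-5-(1,3-dioxolan-2-yl)-7-methoxy-2,3-dihydro-1-benzofuran-3-carboxylate
Product: 11 rac-{(2R,3S)-2-[4-(benzyloxy)-3,5-dimethoxyphenyl]-5-(1,3-dioxolan-2-yl)-7-methoxy-2,3-dihydro-1-benzofuran-3-yl}methanol (trans)
Conditions: LiAlH4, THF, 0 °C; H2O/NaOH work-up
Reagents that add atoms: none
Why: Hydride reduction of the ester to the primary alcohol; at 0 °C reduction outpaces enolisation, so the trans relationship is kept.

Step 10
Reactants: 11 rac-{(2R,3S)-2-[4-(benzyloxy)-3,5-dimethoxyphenyl]-5-(1,3-dioxolan-2-yl)-7-methoxy-2,3-dihydro-1-benzofuran-3-yl}methanol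
Product: 12 {(2R,3S)-2-[4-(benzyloxy)-3,5-dimethoxyphenyl]-5-(1,3-dioxolan-2-yl)-7-methoxy-2,3-dihydro-1-benzofuran-3-yl}methanol
Conditions: Burkholderia cepacia lipase (immobilised), vinyl acetate, t-BuOMe, 30 °C, run just past half conversion
Reagents that add atoms: none
Why: Lipase-catalysed kinetic resolution by irreversible acyl transfer from an enol ester to a primary alcohol whose stereocentre is next to the carbinol carbon, a standard substrate class that includes 2-aryl-3-(hydroxymethyl)dihydrobenzofurans. Running past half conversion should leave the slow (2R,3S) alcohol in high enantiomeric purity, separable from the (2S,3R) acetate by chromatography; the absolute configuration of C2 and C3 is fixed here by separation.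

Step 11
Reactants: 12 {(2R,3S)-2-[4-(benzyloxy)-3,5-dimethoxyphenyl]-5-(1,3-dioxolan-2-yl)-7-methoxy-2,3-dihydro-1-benzofuran-3-yl}methanol
Product: 13 {(2R,3S)-2-[4-(benzyloxy)-3,5-dimethoxyphenyl]-5-(1,3-dioxolan-2-yl)-7-methoxy-2,3-dihydro-1-benzofuran-3-yl}methyl acetate
Conditions: Ac2O, pyridine, DMAP (cat.), CH2Cl2, rt
Reagents that add atoms: acetic anhydride, CC(=O)OC(C)=O
Why: Acetylation covers the primary hydroxyl, which would otherwise be activated in the Mitsunobu step; the acetate is removed later by the hydride of step 20 at no extra cost.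

Step 12
Reactants: 13 {(2R,3S)-2-[4-(benzyloxy)-3,5-dimethoxyphenyl]-5-(1,3-dioxolan-2-yl)-7-methoxy-2,3-dihydro-1-benzofuran-3-yl}methyl acetate
Product: 14 {(2R,3S)-5-(1,3-dioxolan-2-yl)-2-(4-hydroxy-3,5-dimethoxyphenyl)-7-methoxy-2,3-dihydro-1-benzofuran-3-yl}methyl acetate
Conditions: H2 (1 atm), 10% Pd/C, EtOAc, rt
Reagents that add atoms: none
Why: Hydrogenolysis of an aryl benzyl ether; under neutral conditions at 1 atm this should be much faster than cleavage of the cyclic benzylic C2–O1 bond or of the aryl acetal, and the reaction is stopped once the benzyl group is gone.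

Step 13
Reactants: 15 vanillin (4-hydroxy-3-methoxybenzaldehyde)
Product: 16 3-methoxy-4-[(triisopropylsilyl)oxy]benzaldehyde
Conditions: TIPSCl, imidazole, DMF, rt
Reagents that add atoms: chlorotri(propan-2-yl)silane, CC(C)[Si](Cl)(C(C)C)C(C)C
Why: Silylation of the phenol; the bulky aryl silyl ether withstands boron aldol, alkoxide, hydrogenation, Mitsunobu and hydride conditions and leaves with fluoride at the end.

Step 14
Reactants: 17 (R)-4-benzyl-1,3-oxazolidin-2-one, 18 (benzyloxy)acetyl chloride
Product: 20 (R)-4-benzyl-3-[(benzyloxy)acetyl]-1,3-oxazolidin-2-one, via N-lithio oxazolidinone 19 (not isolated)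
Conditions: n-BuLi, THF, −78 °C; then 18, −78 → 0 °C
Reagents that add atoms: none
Why: N-acylation of the lithiated oxazolidinone with an acid chloride, the standard entry to glycolyl imides.

Step 15
Reactants: 20 (R)-4-benzyl-3-[(benzyloxy)acetyl]-1,3-oxazolidin-2-one, 16 3-methoxy-4-[(triisopropylsilyl)oxy]benzaldehyde
Product: 22 (R)-4-benzyl-3-{(2R,3S)-2-(benzyloxy)-3-hydroxy-3-[3-methoxy-4-(triisopropylsilyloxy)phenyl]propanoyl}-1,3-oxazolidin-2-one, via dibutylboron Z-enolate 21 (not isolated)
Conditions: Bu2BOTf, iPr2NEt, CH2Cl2, −78 → 0 °C; then 16, −78 → 0 °C; pH 7 buffer, MeOH, H2O2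
Reagents that add atoms: none
Why: Evans syn glycolate aldol: the Z-boron enolate reacts through a closed chair transition state in which the benzyl group of the (R)-auxiliary blocks one enolate face, so Cβ (2R) and Cα (3S) are set together in the threo relationship. The Cα oxygen emerges free and the Cβ oxygen benzylated, already differentiated.

Step 16
Reactants: 22 (R)-4-benzyl-3-{(2R,3S)-2-(benzyloxy)-3-hydroxy-3-[3-methoxy-4-(triisopropylsilyloxy)phenyl]propanoyl}-1,3-oxazolidin-2-one
Product: 23 methyl (2R,3S)-2-(benzyloxy)-3-hydroxy-3-[3-methoxy-4-(triisopropylsilyloxy)phenyl]propanoate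
Conditions: MeMgBr, MeOH, CH2Cl2, 0 °C; aqueous work-up (17 recovered)
Reagents that add atoms: methanol (delivered as bromomagnesium methoxide), CO
Why: Transesterification of the aldol imide with bromomagnesium methoxide; magnesium chelation directs methoxide to the exocyclic acyl group, and the short, cold treatment avoids retro-aldol cleavage and epimerisation at Cβ.

Step 17
Reactants: 23 methyl (2R,3S)-2-(benzyloxy)-3-hydroxy-3-[3-methoxy-4-(triisopropylsilyloxy)phenyl]propanoate
Product: 24 methyl (2R,3S)-2-(benzyloxy)-3-[(tert-butyldimethylsilyl)oxy]-3-[3-methoxy-4-(triisopropylsilyloxy)phenyl]propanoate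
Conditions: TBSOTf, 2,6-lutidine, CH2Cl2, −78 → 0 °C
Reagents that add atoms: tert-butyldimethylsilyl trifluoromethanesulfonate, CC(C)(C)[Si](C)(C)OS(=O)(=O)C(F)(F)F
Why: Silylation of the hindered benzylic hydroxyl with a silyl triflate and a non-nucleophilic base.

Step 18
Reactants: 24 methyl (2R,3S)-2-(benzyloxy)-3-[(tert-butyldimethylsilyl)oxy]-3-[3-methoxy-4-(triisopropylsilyloxy)phenyl]propanoate
Product: 25 methyl (2R,3S)-3-[(tert-butyldimethylsilyl)oxy]-2-hydroxy-3-[3-methoxy-4-(triisopropylsilyloxy)phenyl]propanoate
Conditions: H2 (1 atm), 10% Pd/C, EtOAc, rt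
Reagents that add atoms: none
Why: Hydrogenolysis of the alkyl benzyl ether frees the Cβ hydroxyl alone; silyl ethers and the ester are not touched under neutral conditions.

Step 19
Reactants: 14 {(2R,3S)-5-(1,3-dioxolan-2-yl)-2-(4-hydroxy-3,5-dimethoxyphenyl)-7-methoxy-2,3-dihydro-1-benzofuran-3-yl}methyl acetate, 25 methyl (2R,3S)-3-[(tert-butyldimethylsilyl)oxy]-2-hydroxy-3-[3-methoxy-4-(triisopropylsilyloxy)phenyl]propanoate
Product: 26 methyl (2S,3S)-2-{4-[(2R,3S)-3-(acetoxymethyl)-5-(1,3-dioxolan-2-yl)-7-methoxy-2,3-dihydro-1-benzofuran-2-yl]-2,6-dimethoxyphenoxy}-3-[(tert-butyldimethylsilyl)oxy]-3-[3-methoxy-4-(triisopropylsilyloxy)phenyl]propanoate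
Conditions: PPh3, DIAD, THF, 0 °C → rt (25 in excess)
Reagents that add atoms: none
Why: Mitsunobu etherification of an α-hydroxy ester, the most reactive class of secondary alcohols in this reaction, with a phenol of suitable acidity. SN2 displacement of the oxyphosphonium group inverts Cβ, so the threo aldol product becomes the erythro aryl ether (2S,3S in the ester, αS,βR after reduction). The phenol is the only free hydroxyl in 14 and the Cβ hydroxyl the only one in 25, so no other pairing is possible.

Step 20
Reactants: 26 methyl (2S,3S)-2-{4-[(2R,3S)-3-(acetoxymethyl)-5-(1,3-dioxolan-2-yl)-7-methoxy-2,3-dihydro-1-benzofuran-2-yl]-2,6-dimethoxyphenoxy}-3-[(tert-butyldimethylsilyl)oxy]-3-[3-methoxy-4-(triisopropylsilyloxy)phenyl]propanoate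
Product: 27 (2R,3S)-3-[(tert-butyldimethylsilyl)oxy]-2-{4-[(2R,3S)-5-(1,3-dioxolan-2-yl)-3-(hydroxymethyl)-7-methoxy-2,3-dihydro-1-benzofuran-2-yl]-2,6-dimethoxyphenoxy}-3-[3-methoxy-4-(triisopropylsilyloxy)phenyl]propan-1-ol
Conditions: LiBH4, THF, 0 °C → rt
Reagents that add atoms: none
Why: Hydride reduction of the α-aryloxy methyl ester to the Cγ alcohol and of the acetate to the C9 alcohol in one operation; silyl ethers and acetal are inert, and the weakly basic reagent should not epimerise Cβ before reduction.

Step 21
Reactants: 27 (2R,3S)-3-[(tert-butyldimethylsilyl)oxy]-2-{4-[(2R,3S)-5-(1,3-dioxolan-2-yl)-3-(hydroxymethyl)-7-methoxy-2,3-dihydro-1-benzofuran-2-yl]-2,6-dimethoxyphenoxy}-3-[3-methoxy-4-(triisopropylsilyloxy)phenyl]propan-1-ol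
Product: 28 (1S,2R)-2-{4-[(2R,3S)-5-(1,3-dioxolan-2-yl)-3-(hydroxymethyl)-7-methoxy-2,3-dihydro-1-benzofuran-2-yl]-2,6-dimethoxyphenoxy}-1-(4-hydroxy-3-methoxyphenyl)propane-1,3-diol
Conditions: Bu4NF, AcOH, THF, 0 °C → rt
Reagents that add atoms: none
Why: Fluoride cleavage of the aryl triisopropylsilyl ether and the benzylic tert-butyldimethylsilyl ether; acetic acid buffers the phenoxide so that the β-aryl ether unit is not exposed to strong base.

Step 22
Reactants: 28 (1S,2R)-2-{4-[(2R,3S)-5-(1,3-dioxolan-2-yl)-3-(hydroxymethyl)-7-methoxy-2,3-dihydro-1-benzofuran-2-yl]-2,6-dimethoxyphenoxy}-1-(4-hydroxy-3-methoxyphenyl)propane-1,3-diol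
Product: 29 (2R,3S)-2-(4-{[(1S,2R)-1,3-dihydroxy-1-(4-hydroxy-3-methoxyphenyl)propan-2-yl]oxy}-3,5-dimethoxyphenyl)-3-(hydroxymethyl)-7-methoxy-2,3-dihydro-1-benzofuran-5-carbaldehyde (CID53356209)
Conditions: 0.5 M HCl, THF–H2O, 0 °C → rt, short reaction time
Reagents that add atoms: water, O
Why: Hydrolysis of an aryl 1,3-dioxolane activated by the para ring oxygen proceeds in dilute acid within minutes, conditions under which the para-hydroxybenzylic alcohol at Cα should not ionise; no stereocentre is touched.

## Compound list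

1 | syringaldehyde (4-hydroxy-3,5-dimethoxybenzaldehyde) | COc1cc(C=O)cc(OC)c1O | starting material
2 | 4-(benzyloxy)-3,5-dimethoxybenzaldehyde | COc1cc(C=O)cc(OC)c1OCc1ccccc1 | intermediate
3 | 2-(benzyloxy)-5-ethynyl-1,3-dimethoxybenzene | COc1cc(C#C)cc(OC)c1OCc1ccccc1 | intermediate
4 | 5-iodovanillin (4-hydroxy-3-iodo-5-methoxybenzaldehyde) | COc1cc(C=O)cc(I)c1O | starting material
5 | 4-formyl-2-iodo-6-methoxyphenyl acetate | COc1cc(C=O)cc(I)c1OC(C)=O | intermediate
6 | 2-{[4-(benzyloxy)-3,5-dimethoxyphenyl]ethynyl}-4-formyl-6-methoxyphenyl acetate | COc1cc(C=O)cc(C#Cc2cc(OC)c(OCc3ccccc3)c(OC)c2)c1OC(C)=O | intermediate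
7 | 3-{[4-(benzyloxy)-3,5-dimethoxyphenyl]ethynyl}-4-hydroxy-5-methoxybenzaldehyde | COc1cc(C#Cc2cc(C=O)cc(OC)c2O)cc(OC)c1OCc1ccccc1 | intermediate
8 | methyl 2-[4-(benzyloxy)-3,5-dimethoxyphenyl]-5-formyl-7-methoxy-1-benzofuran-3-carboxylate | COC(=O)c1c(-c2cc(OC)c(OCc3ccccc3)c(OC)c2)oc2c(OC)cc(C=O)cc12 | intermediate
9 | methyl 2-[4-(benzyloxy)-3,5-dimethoxyphenyl]-5-(1,3-dioxolan-2-yl)-7-methoxy-1-benzofuran-3-carboxylate | COC(=O)c1c(-c2cc(OC)c(OCc3ccccc3)c(OC)c2)oc2c(OC)cc(C3OCCO3)cc12 | intermediate
10 | methyl rac-(2R,3R)-2-[4-(benzyloxy)-3,5-dimethoxyphenyl]-5-(1,3-dioxolan-2-yl)-7-methoxy-2,3-dihydro-1-benzofuran-3-carboxylate (trans, racemate) | COc1cc([C@@H]2Oc3c(OC)cc(C4OCCO4)cc3[C@H]2C(=O)OC)cc(OC)c1OCc1ccccc1.COc1cc([C@H]2Oc3c(OC)cc(C4OCCO4)cc3[C@@H]2C(=O)OC)cc(OC)c1OCc1ccccc1 | intermediate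
11 | rac-{(2R,3S)-2-[4-(benzyloxy)-3,5-dimethoxyphenyl]-5-(1,3-dioxolan-2-yl)-7-methoxy-2,3-dihydro-1-benzofuran-3-yl}methanol (trans, racemate) | COc1cc([C@@H]2Oc3c(OC)cc(C4OCCO4)cc3[C@H]2CO)cc(OC)c1OCc1ccccc1.COc1cc([C@H]2Oc3c(OC)cc(C4OCCO4)cc3[C@@H]2CO)cc(OC)c1OCc1ccccc1 | intermediate
12 | {(2R,3S)-2-[4-(benzyloxy)-3,5-dimethoxyphenyl]-5-(1,3-dioxolan-2-yl)-7-methoxy-2,3-dihydro-1-benzofuran-3-yl}methanol | COc1cc([C@@H]2Oc3c(OC)cc(C4OCCO4)cc3[C@H]2CO)cc(OC)c1OCc1ccccc1 | intermediate
13 | {(2R,3S)-2-[4-(benzyloxy)-3,5-dimethoxyphenyl]-5-(1,3-dioxolan-2-yl)-7-methoxy-2,3-dihydro-1-benzofuran-3-yl}methyl acetate | COc1cc([C@@H]2Oc3c(OC)cc(C4OCCO4)cc3[C@H]2COC(C)=O)cc(OC)c1OCc1ccccc1 | intermediate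
14 | {(2R,3S)-5-(1,3-dioxolan-2-yl)-2-(4-hydroxy-3,5-dimethoxyphenyl)-7-methoxy-2,3-dihydro-1-benzofuran-3-yl}methyl acetate | COc1cc([C@@H]2Oc3c(OC)cc(C4OCCO4)cc3[C@H]2COC(C)=O)cc(OC)c1O | intermediate
15 | vanillin (4-hydroxy-3-methoxybenzaldehyde) | COc1cc(C=O)ccc1O | starting material
16 | 3-methoxy-4-[(triisopropylsilyl)oxy]benzaldehyde | COc1cc(C=O)ccc1O[Si](C(C)C)(C(C)C)C(C)C | intermediate
17 | (R)-4-benzyl-1,3-oxazolidin-2-one | O=C1N[C@H](Cc2ccccc2)CO1 | starting material
18 | (benzyloxy)acetyl chloride | O=C(Cl)COCc1ccccc1 | starting material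
19 | N-lithio-(R)-4-benzyl-1,3-oxazolidin-2-one | [Li+].O=C1[N-][C@H](Cc2ccccc2)CO1 | intermediate (not isolated)
20 | (R)-4-benzyl-3-[(benzyloxy)acetyl]-1,3-oxazolidin-2-one | O=C(COCc1ccccc1)N1C(=O)OC[C@H]1Cc1ccccc1 | intermediate
21 | dibutylboron Z-enolate of 20 | CCCCB(CCCC)O/C(=C\OCc1ccccc1)N1C(=O)OC[C@H]1Cc1ccccc1 | intermediate (not isolated)
22 | (R)-4-benzyl-3-{(2R,3S)-2-(benzyloxy)-3-hydroxy-3-[3-methoxy-4-(triisopropylsilyloxy)phenyl]propanoyl}-1,3-oxazolidin-2-one | O=C([C@H](OCc1ccccc1)[C@@H](O)c1ccc(O[Si](C(C)C)(C(C)C)C(C)C)c(OC)c1)N1C(=O)OC[C@H]1Cc1ccccc1 | intermediate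
23 | methyl (2R,3S)-2-(benzyloxy)-3-hydroxy-3-[3-methoxy-4-(triisopropylsilyloxy)phenyl]propanoate | COC(=O)[C@H](OCc1ccccc1)[C@@H](O)c1ccc(O[Si](C(C)C)(C(C)C)C(C)C)c(OC)c1 | intermediate
24 | methyl (2R,3S)-2-(benzyloxy)-3-[(tert-butyldimethylsilyl)oxy]-3-[3-methoxy-4-(triisopropylsilyloxy)phenyl]propanoate | COC(=O)[C@H](OCc1ccccc1)[C@@H](O[Si](C)(C)C(C)(C)C)c1ccc(O[Si](C(C)C)(C(C)C)C(C)C)c(OC)c1 | intermediate
25 | methyl (2R,3S)-3-[(tert-butyldimethylsilyl)oxy]-2-hydroxy-3-[3-methoxy-4-(triisopropylsilyloxy)phenyl]propanoate | COC(=O)[C@H](O)[C@@H](O[Si](C)(C)C(C)(C)C)c1ccc(O[Si](C(C)C)(C(C)C)C(C)C)c(OC)c1 | intermediate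
26 | methyl (2S,3S)-2-{4-[(2R,3S)-3-(acetoxymethyl)-5-(1,3-dioxolan-2-yl)-7-methoxy-2,3-dihydro-1-benzofuran-2-yl]-2,6-dimethoxyphenoxy}-3-[(tert-butyldimethylsilyl)oxy]-3-[3-methoxy-4-(triisopropylsilyloxy)phenyl]propanoate | COC(=O)[C@@H](Oc1c(OC)cc([C@@H]2Oc3c(OC)cc(C4OCCO4)cc3[C@H]2COC(C)=O)cc1OC)[C@@H](O[Si](C)(C)C(C)(C)C)c1ccc(O[Si](C(C)C)(C(C)C)C(C)C)c(OC)c1 | intermediate
27 | (2R,3S)-3-[(tert-butyldimethylsilyl)oxy]-2-{4-[(2R,3S)-5-(1,3-dioxolan-2-yl)-3-(hydroxymethyl)-7-methoxy-2,3-dihydro-1-benzofuran-2-yl]-2,6-dimethoxyphenoxy}-3-[3-methoxy-4-(triisopropylsilyloxy)phenyl]propan-1-ol | COc1cc([C@H](O[Si](C)(C)C(C)(C)C)[C@@H](CO)Oc2c(OC)cc([C@@H]3Oc4c(OC)cc(C5OCCO5)cc4[C@H]3CO)cc2OC)ccc1O[Si](C(C)C)(C(C)C)C(C)C | intermediate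
28 | (1S,2R)-2-{4-[(2R,3S)-5-(1,3-dioxolan-2-yl)-3-(hydroxymethyl)-7-methoxy-2,3-dihydro-1-benzofuran-2-yl]-2,6-dimethoxyphenoxy}-1-(4-hydroxy-3-methoxyphenyl)propane-1,3-diol | COc1cc([C@H](O)[C@@H](CO)Oc2c(OC)cc([C@@H]3Oc4c(OC)cc(C5OCCO5)cc4[C@H]3CO)cc2OC)ccc1O | intermediate
29 | (2R,3S)-2-(4-{[(1S,2R)-1,3-dihydroxy-1-(4-hydroxy-3-methoxyphenyl)propan-2-yl]oxy}-3,5-dimethoxyphenyl)-3-(hydroxymethyl)-7-methoxy-2,3-dihydro-1-benzofuran-5-carbaldehyde (CID53356209) | COc1cc([C@H](O)[C@@H](CO)Oc2c(OC)cc([C@@H]3Oc4c(OC)cc(C=O)cc4[C@H]3CO)cc2OC)ccc1O | target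

## Step count and least certain steps

Total: 22 steps. Longest linear sequence: 15 steps (1, 2, 4–12, 19–22, from syringaldehyde 1). The glycerate fragment takes six steps (13–18) and joins at step 19.

**Step 6 (key step).** The most likely failure is loss of the carbonylation: protonolysis of the C3–Pd bond, or cycloisomerisation without palladium, before CO has inserted. HCl is produced in each turnover, and the formyl-bearing phenol is a slow nucleophile, so the palladium-bound alkyne has time to follow other paths.
- Fallback: the same two bonds are made in separate operations. Starting from 7, iodocyclisation (I2, NaHCO3, MeCN, rt) gives 2-[4-(benzyloxy)-3,5-dimethoxyphenyl]-3-iodo-7-methoxy-1-benzofuran-5-carbaldehyde F1. Methoxycarbonylation of the C3–I bond (Pd(OAc)2, 1,1'-bis(diphenylphosphino)ferrocene, CO, Et3N, MeOH–DMF, 70 °C) then returns to the route at 8.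

**Step 19 (Mitsunobu etherification).** Substitution may be too slow. The phenol oxygen lies between two methoxy groups and the carbinol carbon is β-branched, so the betaine can be consumed by side reactions (hydrazide alkylation, silyl migration from the Cα to the Cβ oxygen, elimination) before the ether forms.
- Fallback: activation and displacement are separated. Starting from 25, Tf2O and 2,6-lutidine (CH2Cl2, −78 °C) give methyl (2R,3S)-3-[(tert-butyldimethylsilyl)oxy]-3-[3-methoxy-4-(triisopropylsilyloxy)phenyl]-2-[(trifluoromethanesulfonyl)oxy]propanoate F2. The caesium phenoxide of 14 (Cs2CO3, MeCN, −20 °C → rt) displaces the triflate with inversion, returning to the route at 26.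

**Step 10 (kinetic resolution).** The enzyme may discriminate poorly, because the stereocentre is one carbon away from the reacting hydroxyl and both enantiomers carry the same large aryl groups. The sense of the preference is also an assumption.
- Fallback: the resolving handle is moved onto the stereocentre itself. Starting from 10, saponification (LiOH, THF–H2O) gives rac-trans-2-[4-(benzyloxy)-3,5-dimethoxyphenyl]-5-(1,3-dioxolan-2-yl)-7-methoxy-2,3-dihydro-1-benzofuran-3-carboxylic acid F3.
- Coupling through the mixed pivalic anhydride with lithiated (S)-4-benzyl-1,3-oxazolidin-2-one gives two diastereomeric imides, separated by chromatography: (S)-4-benzyl-3-{[(2R,3R)-2-[4-(benzyloxy)-3,5-dimethoxyphenyl]-5-(1,3-dioxolan-2-yl)-7-methoxy-2,3-dihydro-1-benzofuran-3-yl]carbonyl}-1,3-oxazolidin-2-one F4 and its (2S,3S)-acyl diastereomer F5.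
- LiBH4 cleaves F4 reductively and returns to the route at 12, bypassing 11.

**Step 5 (freeing the alkynylphenol).** Premature ring closure is the risk. Under basic methanolysis the phenoxide, helped by traces of copper or palladium, can add to the alkyne and give the carbonyl-free 2-arylbenzofuran, which is lost to the key step.
- Fallback: a protecting group removed without base. Starting from 4, silylation (TBSCl, imidazole, DMF) gives 4-[(tert-butyldimethylsilyl)oxy]-3-iodo-5-methoxybenzaldehyde F6.
- Sonogashira coupling with 3 gives 3-{[4-(benzyloxy)-3,5-dimethoxyphenyl]ethynyl}-4-[(tert-butyldimethylsilyl)oxy]-5-methoxybenzaldehyde F7.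
- Buffered fluoride (Bu4NF, AcOH, THF, −20 °C) returns to the route at 7.

## Further compounds

F1 | step 6 | 2-[4-(benzyloxy)-3,5-dimethoxyphenyl]-3-iodo-7-methoxy-1-benzofuran-5-carbaldehyde | COc1cc(-c2oc3c(OC)cc(C=O)cc3c2I)cc(OC)c1OCc1ccccc1
F2 | step 19 | methyl (2R,3S)-3-[(tert-butyldimethylsilyl)oxy]-3-[3-methoxy-4-(triisopropylsilyloxy)phenyl]-2-[(trifluoromethanesulfonyl)oxy]propanoate | COC(=O)[C@H](OS(=O)(=O)C(F)(F)F)[C@@H](O[Si](C)(C)C(C)(C)C)c1ccc(O[Si](C(C)C)(C(C)C)C(C)C)c(OC)c1
F3 | step 10 | rac-trans-2-[4-(benzyloxy)-3,5-dimethoxyphenyl]-5-(1,3-dioxolan-2-yl)-7-methoxy-2,3-dihydro-1-benzofuran-3-carboxylic acid ((2R,3R) and (2S,3S)) | COc1cc([C@@H]2Oc3c(OC)cc(C4OCCO4)cc3[C@H]2C(O)=O)cc(OC)c1OCc1ccccc1.COc1cc([C@H]2Oc3c(OC)cc(C4OCCO4)cc3[C@@H]2C(O)=O)cc(OC)c1OCc1ccccc1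
F4 | step 10 | (S)-4-benzyl-3-{[(2R,3R)-2-[4-(benzyloxy)-3,5-dimethoxyphenyl]-5-(1,3-dioxolan-2-yl)-7-methoxy-2,3-dihydro-1-benzofuran-3-yl]carbonyl}-1,3-oxazolidin-2-one | COc1cc([C@@H]2Oc3c(OC)cc(C4OCCO4)cc3[C@H]2C(=O)N2C(=O)OC[C@@H]2Cc2ccccc2)cc(OC)c1OCc1ccccc1
F5 | step 10 | (S)-4-benzyl-3-{[(2S,3S)-2-[4-(benzyloxy)-3,5-dimethoxyphenyl]-5-(1,3-dioxolan-2-yl)-7-methoxy-2,3-dihydro-1-benzofuran-3-yl]carbonyl}-1,3-oxazolidin-2-one | COc1cc([C@H]2Oc3c(OC)cc(C4OCCO4)cc3[C@@H]2C(=O)N2C(=O)OC[C@@H]2Cc2ccccc2)cc(OC)c1OCc1ccccc1
F6 | step 5 | 4-[(tert-butyldimethylsilyl)oxy]-3-iodo-5-methoxybenzaldehyde | COc1cc(C=O)cc(I)c1O[Si](C)(C)C(C)(C)C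
F7 | step 5 | 3-{[4-(benzyloxy)-3,5-dimethoxyphenyl]ethynyl}-4-[(tert-butyldimethylsilyl)oxy]-5-methoxybenzaldehyde | COc1cc(C#Cc2cc(C=O)cc(OC)c2O[Si](C)(C)C(C)(C)C)cc(OC)c1OCc1ccccc1
A1 | alternative 1 | ethyl (2S,3S)-3-[4-(benzyloxy)-3-methoxyphenyl]-2-{4-[(2R,3S)-3-{[(tert-butyldimethylsilyl)oxy]methyl}-5-(1,3-dioxolan-2-yl)-7-methoxy-2,3-dihydro-1-benzofuran-2-yl]-2,6-dimethoxyphenoxy}-3-hydroxypropanoate (erythro) | COc1cc([C@H](O)[C@@H](C(=O)OCC)Oc2c(OC)cc([C@@H]3Oc4c(OC)cc(C5OCCO5)cc4[C@H]3CO[Si](C)(C)C(C)(C)C)cc2OC)ccc1OCc1ccccc1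
A2 | alternative 1 | ethyl diazoacetate | CCOC(=O)C=[N+]=[N-]
A3 | alternative 1 | 4-(benzyloxy)-3-methoxybenzaldehyde | COc1cc(C=O)ccc1OCc1ccccc1
A4 | alternative 1 | 4-[(2R,3S)-3-{[(tert-butyldimethylsilyl)oxy]methyl}-5-(1,3-dioxolan-2-yl)-7-methoxy-2,3-dihydro-1-benzofuran-2-yl]-2,6-dimethoxyphenol | COc1cc([C@@H]2Oc3c(OC)cc(C4OCCO4)cc3[C@H]2CO[Si](C)(C)C(C)(C)C)cc(OC)c1O
A5 | alternative 2 | methyl (2R,3R)-5-bromo-2-[3,5-dimethoxy-4-(methanesulfonyloxy)phenyl]-7-methoxy-2,3-dihydro-1-benzofuran-3-carboxylate (trans) | COc1cc([C@@H]2Oc3c(OC)cc(Br)cc3[C@H]2C(=O)OC)cc(OC)c1OS(C)(=O)=O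
A6 | alternative 2 | (2R)-6-bromo-2-[3,5-dimethoxy-4-(methanesulfonyloxy)phenyl]-8-methoxy-2,3-dihydro-4H-chromen-4-one | COc1cc([C@H]2CC(=O)c3cc(Br)cc(OC)c3O2)cc(OC)c1OS(C)(=O)=O
A7 | alternative 3 | (S)-4-benzyl-3-{[(2R,3R)-5-formyl-2-(4-hydroxy-3,5-dimethoxyphenyl)-7-methoxy-2,3-dihydro-1-benzofuran-3-yl]carbonyl}-1,3-oxazolidin-2-one (trans) | COc1cc([C@@H]2Oc3c(OC)cc(C=O)cc3[C@H]2C(=O)N2[C@@H](Cc3ccccc3)COC2=O)cc(OC)c1O
A8 | alternative 3 | (S)-4-benzyl-3-[(E)-3-(4-hydroxy-3,5-dimethoxyphenyl)prop-2-enoyl]-1,3-oxazolidin-2-one | COc1cc(/C=C/C(=O)N2[C@@H](Cc3ccccc3)COC2=O)cc(OC)c1O
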